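**Retrosynthetic overview**

1. The target is reached from a tetracyclic trimethoxyarene enone by CBS reduction of the C1 ketone, oxidation of the arene to the 11,14-quinone and cleavage of the C12 methyl ether.
2. That enone is made in one pot from two monocyclic halves, an ortho-bromo benzaldehyde (ring C as arene, Br on C8, CHO = C20 on C9) and a cis alkynoic keto acid (ring A). Pd-arylative 5-exo-dig lactonisation forms O–C6 and C7–C8, then aldol condensation forms C10=C20 and closes ring B.
3. Enabling feature: ring B (C5–C6–C7–C8–C9–C20–C10) has two double bonds, C6=C7 and C10=C20, that flank C5. C6 is γ to the C19 carboxyl on C4 (retron of a γ-alkynoic acid), C10 is α to C1 (carbinol raised to the ketone), and C7 and C20 sit ortho on C8 and C9.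
4. The alkynoic acid comes from a Diels–Alder reaction of (5R)-5-menthyloxyfuranone with a 2-siloxydiene (ring A, C5), lactone-enolate methylation (C4), hydrolysis and Ohira–Bestmann homologation. The bromo aldehyde comes from 1,2,4-trimethoxybenzene.
5. Ring order: ring C (bought as arene), ring A (Diels–Alder), lactone (first event of the key step), ring B (last).

Key step: step 9

Remark: icetexane numbering is used (ring A: C1–C5, C10; ring B: C5, C6, C7, C8, C9, C20, C10; ring C: C8, C9, C11–C14; lactone carbonyl C19 on C4, lactone oxygen on C6); the menthyloxy butenolide and the siloxydiene are taken to be commercial.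

**Route**

Step 1
Reactants: 1 1,2,4-trimethoxybenzene
Product: 3 2-(2,3,6-trimethoxyphenyl)propan-2-ol, via aryllithium 2 (not isolated)
Conditions: n-BuLi, TMEDA, THF, 0 °C; acetone, −78 °C → rt; H2O
Reagents that add atoms: acetone CC(C)=O
Why: Directed ortho-lithiation takes place at C3, the only ring position flanked by two methoxy groups, and the aryllithium undergoes 1,2-addition to acetone.

Step 2
Reactants: 3 2-(2,3,6-trimethoxyphenyl)propan-2-ol
Product: 4 1,2,4-trimethoxy-3-(propan-2-yl)benzene
Conditions: Et3SiH, CF3CO2H, CH2Cl2, 0 °C → rt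
Reagents that add atoms: none
Why: Ionic hydrogenation, in which the acid ionises the tertiary benzylic alcohol to a cation stabilised by two ortho methoxy groups and the silane delivers hydride to it.

Step 3
Reactants: 4 1,2,4-trimethoxy-3-(propan-2-yl)benzene
Product: 5 1-bromo-2,4,5-trimethoxy-3-(propan-2-yl)benzene
Conditions: NBS, MeCN, 0 °C → rt
Reagents that add atoms: N-bromosuccinimide O=C1CCC(=O)N1Br
Why: Electrophilic aromatic bromination should go to the free position that is ortho to one methoxy group and para to another (the later C8), the more activated of the two open sites.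

Step 4
Reactants: 5 1-bromo-2,4,5-trimethoxy-3-(propan-2-yl)benzene
Product: 7 2-bromo-3,5,6-trimethoxy-4-(propan-2-yl)benzaldehyde, via chloro ether 6 (not isolated)
Conditions: Cl2CHOMe, TiCl4, CH2Cl2, −78 → 0 °C; H2O
Reagents that add atoms: dichloromethyl methyl ether COC(Cl)Cl; water O
Why: Rieche formylation (Friedel–Crafts type) can only take the one remaining ring position (the later C9), which a methoxy group activates from the ortho side, and the chloro ether 6 is hydrolysed to the aldehyde on work-up.

Step 5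
Reactants: 8 (5R)-5-(l-menthyloxy)furan-2(5H)-one; 9 2-(trimethylsilyloxy)buta-1,3-diene
Product: 10 (3R,3aR,7aS)-3-(l-menthyloxy)-5-(trimethylsilyloxy)-3a,4,7,7a-tetrahydro-2-benzofuran-1(3H)-one
Conditions: toluene, BHT (cat.), 120 °C, sealed tube
Reagents that add atoms: none
Why: Thermal Diels–Alder reaction of the chiral butenolide, in which the diene adds to the face anti to the menthyloxy group (this sets C5 and the cis ring fusion) and its nucleophilic CH2 terminus next to the siloxy carbon bonds to the β-carbon C5 of the lactone (para rule), so that the masked ketone lands on C1.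

Step 6
Reactants: 10 (3R,3aR,7aS)-3-(l-menthyloxy)-5-(trimethylsilyloxy)-3a,4,7,7a-tetrahydro-2-benzofuran-1(3H)-one
Product: 12 (3R,3aR,7aS)-3-(l-menthyloxy)-7a-methyl-5-(trimethylsilyloxy)-3a,4,7,7a-tetrahydro-2-benzofuran-1(3H)-one, via lithium enolate 11 (not isolated)
Conditions: LiN(iPr)2, THF, −78 °C; MeI, −78 → −30 °C; aq. NaHCO3
Reagents that add atoms: iodomethane CI
Why: Alkylation of the lactone enolate at the ring-fusion carbon C4 should occur on the convex face and keep the lactone cis-fused, so the quaternary centre is set with the methyl group trans to C6 (C19 and C6 cis), while the silyl enol ether is inert to the amide base.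

Step 7
Reactants: 12 (3R,3aR,7aS)-3-(l-menthyloxy)-7a-methyl-5-(trimethylsilyloxy)-3a,4,7,7a-tetrahydro-2-benzofuran-1(3H)-one
Product: 14 (3aR,7aS)-3-hydroxy-7a-methylhexahydro-2-benzofuran-1,5-dione (lactol, both C3 epimers), via keto acetal 13 (not isolated)
Conditions: CF3CO2H–H2O (4:1), 60 °C
Reagents that add atoms: water O
Why: Acid hydrolysis cleaves the silyl enol ether to the C1 ketone and then the acylal-type menthyl acetal to the lactol, whose ring keeps C5 locked cis to C19 and shields it from epimerisation.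

Step 8
Reactants: 14 (3aR,7aS)-3-hydroxy-7a-methylhexahydro-2-benzofuran-1,5-dione
Product: 15 (1S,2S)-2-ethynyl-1-methyl-4-oxocyclohexane-1-carboxylic acid
Conditions: dimethyl (1-diazo-2-oxopropyl)phosphonate, K2CO3, MeOH, 0 °C → rt; then aq. HCl to pH 3
Reagents that add atoms: dimethyl (1-diazo-2-oxopropyl)phosphonate CC(=O)C(=[N+]=[N-])P(=O)(OC)OC
Why: Ohira–Bestmann (Seyferth–Gilbert) homologation of the aldehyde tautomer of the lactol carboxylate should give the terminal alkyne, since aldehydes react far faster than ketones and addition of the diazophosphonate anion is expected to outpace enolisation of the α-branched aldehyde, so that C5 keeps its configuration.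

Step 9
Reactants: 15 (1S,2S)-2-ethynyl-1-methyl-4-oxocyclohexane-1-carboxylic acid; 7 2-bromo-3,5,6-trimethoxy-4-(propan-2-yl)benzaldehyde
Product: 18 (4S,5R)-11,12,14-trimethoxy-1-oxoicetexa-6,8,10(20),11,13-pentaen-19,6-olide, via aryl enol lactone 16 (not isolated), via aldol adduct 17 (not isolated)
Conditions: Pd(PPh3)4 (5 mol %), K2CO3, 4 Å MS, DMF, 70 °C, then 110 °C
Reagents that add atoms: none
Why: Zerovalent palladium inserts into the C8–Br bond of 7 (activated by the ortho formyl group), the arylpalladium bromide binds the terminal alkyne of the carboxylate of 15, and the C19 carboxylate attacks C6 on the face anti to palladium (5-exo-dig anti-oxypalladation, lactone ring closed); reductive elimination then joins C7 to C8 and gives 16 with the aryl group cis to C5. The closest known reaction types are the palladium-catalysed arylative cyclisation of 4-alkynoic acids with aryl halides to (E)-arylidene butyrolactones and the Claisen–Schmidt aldol condensation. At 110 °C carbonate forms the C10 enolate of the C1 ketone, which adds to the C20 aldehyde (7-enolexo-exo-trig closure of ring B, the last ring, giving 17), and E1cB loss of water gives the enone 18. No lasting stereocentre is made: C4 and C5 are spectators, the C6=C7 geometry follows from the anti addition, and both new double bonds are then held in ring B. The step needs arylative lactonisation to outrun alkynyl–aryl coupling and plain cycloisomerisation of the acid, which the carboxylate placed γ and cis to the alkyne on ring A secures, and it needs the aldol to use C10 and not C2, which the tether secures because only the C10 enolate can reach C20 through a seven-membered transition state. The ortho placement of Br (on C8) and CHO (on C9) in 7 decides which arene carbon meets C7 and which carries C20.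

Step 10
Reactants: 18 (4S,5R)-11,12,14-trimethoxy-1-oxoicetexa-6,8,10(20),11,13-pentaen-19,6-olide
Product: 19 (1R,4S,5R)-1-hydroxy-11,12,14-trimethoxyicetexa-6,8,10(20),11,13-pentaen-19,6-olide
Conditions: (S)-2-methyl-CBS-oxazaborolidine (0.3 equiv), catecholborane, toluene, −78 °C; pH 7 buffer
Reagents that add atoms: none
Why: Corey–Bakshi–Shibata reduction under reagent control, in which the fully substituted alkylidene carbon C10 is the large group and C2 the small one, so the (S)-catalyst should deliver hydride to the face that gives the (1R)-carbinol (OH cis to the lactone), which is also the convex face of the cis-fused ring A, while catecholborane at −78 °C leaves the enol lactone and the alkenes alone.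

Step 11
Reactants: 19 (1R,4S,5R)-1-hydroxy-11,12,14-trimethoxyicetexa-6,8,10(20),11,13-pentaen-19,6-olide
Product: 20 (1R,4S,5R)-1-hydroxy-12-methoxy-11,14-dioxoicetexa-6,8,10(20),12-tetraen-19,6-olide
Conditions: (NH4)2Ce(NO3)6, MeCN–H2O (2:1), 0 °C, 10 min
Reagents that add atoms: water O
Why: Oxidative demethylation by tetravalent cerium should convert the para-dimethoxy pair on C11 and C14 into the para-quinone, while the C12 methoxy group remains as a vinylogous ester and the short cold reaction spares the enol lactone and the carbinol.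

Step 12
Reactants: 20 (1R,4S,5R)-1-hydroxy-12-methoxy-11,14-dioxoicetexa-6,8,10(20),12-tetraen-19,6-olide
Product: 21 (1R,4S,5R)-1,12-dihydroxy-11,14-dioxoicetexa-6,8,10(20),12-tetraen-19,6-olide
Conditions: BCl3, CH2Cl2, −78 → −20 °C; pH 4 buffer
Reagents that add atoms: none
Why: Chelation-controlled ether cleavage, in which BCl3 binds between the C11 carbonyl oxygen and the C12 methoxy oxygen and chloride removes the methyl group by SN2, while the enol lactone and the C1 carbinol (held as a borate until hydrolysis and deactivated towards ionisation by the quinone) should survive at low temperature.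

**Compound list**

1 | 1,2,4-trimethoxybenzene | COc1ccc(OC)c(OC)c1 | starting material
2 | (2,3,6-trimethoxyphenyl)lithium | COc1ccc(OC)c(OC)c1[Li] | intermediate
3 | 2-(2,3,6-trimethoxyphenyl)propan-2-ol | COc1ccc(OC)c(OC)c1C(C)(C)O | intermediate
4 | 1,2,4-trimethoxy-3-(propan-2-yl)benzene | COc1ccc(OC)c(OC)c1C(C)C | intermediate
5 | 1-bromo-2,4,5-trimethoxy-3-(propan-2-yl)benzene | COc1c(Br)cc(OC)c(OC)c1C(C)C | intermediate
6 | 1-bromo-2-[chloro(methoxy)methyl]-3,4,6-trimethoxy-5-(propan-2-yl)benzene | COC(Cl)c1c(Br)c(OC)c(C(C)C)c(OC)c1OC | intermediate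
7 | 2-bromo-3,5,6-trimethoxy-4-(propan-2-yl)benzaldehyde | COc1c(Br)c(C=O)c(OC)c(OC)c1C(C)C | intermediate
8 | (5R)-5-{[(1R,2S,5R)-5-methyl-2-(propan-2-yl)cyclohexyl]oxy}furan-2(5H)-one | C[C@@H]1CC[C@H]([C@@H](C1)O[C@@H]2OC(=O)C=C2)C(C)C | starting material
9 | 2-(trimethylsilyloxy)buta-1,3-diene | C=CC(=C)O[Si](C)(C)C | starting material
10 | (3R,3aR,7aS)-3-(l-menthyloxy)-5-(trimethylsilyloxy)-3a,4,7,7a-tetrahydro-2-benzofuran-1(3H)-one (cis-fused) | C[C@@H]1CC[C@H]([C@@H](C1)O[C@@H]2OC(=O)[C@H]3CC=C(O[Si](C)(C)C)C[C@@H]23)C(C)C | intermediate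
11 | lithium enolate of 10 (enolate carbon = ring-fusion carbon C4) | C[C@@H]1CC[C@H]([C@@H](C1)O[C@@H]2OC(O[Li])=C3CC=C(O[Si](C)(C)C)C[C@@H]23)C(C)C | intermediate
12 | (3R,3aR,7aS)-3-(l-menthyloxy)-7a-methyl-5-(trimethylsilyloxy)-3a,4,7,7a-tetrahydro-2-benzofuran-1(3H)-one | C[C@@H]1CC[C@H]([C@@H](C1)O[C@@H]2OC(=O)[C@@]3(C)CC=C(O[Si](C)(C)C)C[C@@H]23)C(C)C | intermediate
13 | (3R,3aR,7aS)-3-(l-menthyloxy)-7a-methylhexahydro-2-benzofuran-1,5-dione | C[C@@H]1CC[C@H]([C@@H](C1)O[C@@H]2OC(=O)[C@@]3(C)CCC(=O)C[C@@H]23)C(C)C | intermediate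
14 | (3aR,7aS)-3-hydroxy-7a-methylhexahydro-2-benzofuran-1,5-dione (lactol, C3 epimers; ring tautomer of the aldehyde acid) | OC1OC(=O)[C@@]2(C)CCC(=O)C[C@@H]12 | intermediate
15 | (1S,2S)-2-ethynyl-1-methyl-4-oxocyclohexane-1-carboxylic acid (ethynyl cis to CO2H) | OC(=O)[C@@]1(C)CCC(=O)C[C@H]1C#C | intermediate
16 | (3E,3aR,7aS)-3-{[2-formyl-3,4,6-trimethoxy-5-(propan-2-yl)phenyl]methylidene}-7a-methylhexahydro-2-benzofuran-1,5-dione | O=Cc1c(OC)c(OC)c(C(C)C)c(OC)c1/C=C2/OC(=O)[C@@]3(C)CCC(=O)C[C@@H]23 | intermediate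
17 | (4S,5R)-20-hydroxy-11,12,14-trimethoxy-1-oxoicetexa-6,8,11,13-tetraen-19,6-olide (C10, C20 epimers) | COc1c(C(C)C)c(OC)c(OC)c2c1C=C3OC(=O)[C@@]4(C)CCC(=O)C(C2O)[C@@H]34 | intermediate
18 | (4S,5R)-11,12,14-trimethoxy-1-oxoicetexa-6,8,10(20),11,13-pentaen-19,6-olide | COc1c(C(C)C)c(OC)c(OC)c2c1C=C3OC(=O)[C@@]4(C)CCC(=O)C(=C2)[C@@H]34 | intermediate
19 | (1R,4S,5R)-1-hydroxy-11,12,14-trimethoxyicetexa-6,8,10(20),11,13-pentaen-19,6-olide | COc1c(C(C)C)c(OC)c(OC)c2c1C=C3OC(=O)[C@@]4(C)CC[C@@H](O)C(=C2)[C@@H]34 | intermediate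
20 | (1R,4S,5R)-1-hydroxy-12-methoxy-11,14-dioxoicetexa-6,8,10(20),12-tetraen-19,6-olide | CC(C)C1=C(OC)C(=O)C2=C(C=C3OC(=O)[C@@]4(C)CC[C@@H](O)C(=C2)[C@@H]34)C1=O | intermediate
21 | (1R,4S,5R)-1,12-dihydroxy-11,14-dioxoicetexa-6,8,10(20),12-tetraen-19,6-olide | CC(C)C1=C(O)C(=O)C2=C(C=C3OC(=O)[C@@]4(C)CC[C@@H](O)C(=C2)[C@@H]34)C1=O | target

**Step count and risks**

Total step count: 12. Longest linear sequence: 8 steps (steps 5–8 or 1–4, then 9–12).

Steps most likely to fail:

1. Step 9. Oxidative addition into the hindered, electron-rich bromide may be slow, so that cycloisomerisation of 15 without aryl transfer or alkynyl–aryl coupling takes over; the enol lactone may also be opened during the hot basic aldol stage. The fallback sets out from 15 and 7 and comes back at 18. Iodolactonisation of 15 (I2, NaHCO3, MeCN, 0 °C; anti addition puts iodine cis to C5) should give (3E,3aR,7aS)-3-(iodomethylidene)-7a-methylhexahydro-2-benzofuran-1,5-dione F1. Miyaura borylation of 7 (B2pin2, Pd(dppf)Cl2, KOAc, dioxane, 90 °C) should give 3,5,6-trimethoxy-4-(propan-2-yl)-2-(4,4,5,5-tetramethyl-1,3,2-dioxaborolan-2-yl)benzaldehyde F2. Suzuki–Miyaura coupling of F1 with F2 (Pd(PPh3)4, anhydrous K3PO4, dioxane, 80 °C) should give 16 with retained geometry, now isolated. Acid-catalysed aldol condensation (TsOH, toluene, 80 °C, water removal) then closes ring B to 18.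

2. Step 12. The Lewis acid may ionise or chlorinate the C1 allylic carbinol before the methyl ether is cleaved. The fallback sets out from 19 and comes back at 21. Silylation of 19 (TBSOTf, 2,6-lutidine, CH2Cl2, −78 °C) should give the C1 silyl ether (1R,4S,5R)-1-(tert-butyldimethylsilyloxy)-11,12,14-trimethoxyicetexa-6,8,10(20),11,13-pentaen-19,6-olide F3. Oxidation with (NH4)2Ce(NO3)6 should give the methoxyquinone silyl ether (1R,4S,5R)-1-(tert-butyldimethylsilyloxy)-12-methoxy-11,14-dioxoicetexa-6,8,10(20),12-tetraen-19,6-olide F4. BCl3 at −78 °C should give the hydroxyquinone silyl ether (1R,4S,5R)-1-(tert-butyldimethylsilyloxy)-12-hydroxy-11,14-dioxoicetexa-6,8,10(20),12-tetraen-19,6-olide F5. HF·pyridine in THF then removes the silyl group to reach 21.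

3. Step 11. Oxidation may not stop at the quinone (attack on the electron-rich C6=C7 and C10=C20 alkenes), and the acidic medium may ionise the C1 carbinol (epimerisation or allylic shift) before ring C is oxidised. The fallback sets out from 18, which has no carbinol yet, and comes back at 21. BBr3 (CH2Cl2, −78 → 0 °C) should remove all three methyl groups to give the triol ketone (4S,5R)-11,12,14-trihydroxy-1-oxoicetexa-6,8,10(20),11,13-pentaen-19,6-olide F6. Air oxidation (O2, EtOAc, rt) of this hydroxyhydroquinone should give the hydroxyquinone ketone (4S,5R)-12-hydroxy-1,11,14-trioxoicetexa-6,8,10(20),12-tetraen-19,6-olide F7. Luche reduction (NaBH4, CeCl3·7H2O, MeOH–THF, −78 °C) should reduce both the quinone and the C1 ketone, with hydride expected on the convex face anti to the lactone, to give the hydroquinone carbinol (1R,4S,5R)-1,11,12,14-tetrahydroxyicetexa-6,8,10(20),11,13-pentaen-19,6-olide F8. Air on work-up reoxidises F8 to 21; here the C1 configuration rests on substrate control alone.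

**Further compounds**

F1 | step 9 | (3E,3aR,7aS)-3-(iodomethylidene)-7a-methylhexahydro-2-benzofuran-1,5-dione | I/C=C1/OC(=O)[C@@]2(C)CCC(=O)C[C@@H]12
F2 | step 9 | 3,5,6-trimethoxy-4-(propan-2-yl)-2-(4,4,5,5-tetramethyl-1,3,2-dioxaborolan-2-yl)benzaldehyde | COc1c(B2OC(C)(C)C(C)(C)O2)c(C=O)c(OC)c(OC)c1C(C)C
F3 | step 12 | (1R,4S,5R)-1-(tert-butyldimethylsilyloxy)-11,12,14-trimethoxyicetexa-6,8,10(20),11,13-pentaen-19,6-olide | COc1c(C(C)C)c(OC)c(OC)c2c1C=C3OC(=O)[C@@]4(C)CC[C@@H](O[Si](C)(C)C(C)(C)C)C(=C2)[C@@H]34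
F4 | step 12 | (1R,4S,5R)-1-(tert-butyldimethylsilyloxy)-12-methoxy-11,14-dioxoicetexa-6,8,10(20),12-tetraen-19,6-olide | CC(C)C1=C(OC)C(=O)C2=C(C=C3OC(=O)[C@@]4(C)CC[C@@H](O[Si](C)(C)C(C)(C)C)C(=C2)[C@@H]34)C1=O
F5 | step 12 | (1R,4S,5R)-1-(tert-butyldimethylsilyloxy)-12-hydroxy-11,14-dioxoicetexa-6,8,10(20),12-tetraen-19,6-olide | CC(C)C1=C(O)C(=O)C2=C(C=C3OC(=O)[C@@]4(C)CC[C@@H](O[Si](C)(C)C(C)(C)C)C(=C2)[C@@H]34)C1=O
F6 | step 11 | (4S,5R)-11,12,14-trihydroxy-1-oxoicetexa-6,8,10(20),11,13-pentaen-19,6-olide | Oc1c(C(C)C)c(O)c(O)c2c1C=C3OC(=O)[C@@]4(C)CCC(=O)C(=C2)[C@@H]34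
F7 | step 11 | (4S,5R)-12-hydroxy-1,11,14-trioxoicetexa-6,8,10(20),12-tetraen-19,6-olide | CC(C)C1=C(O)C(=O)C2=C(C=C3OC(=O)[C@@]4(C)CCC(=O)C(=C2)[C@@H]34)C1=O
F8 | step 11 | (1R,4S,5R)-1,11,12,14-tetrahydroxyicetexa-6,8,10(20),11,13-pentaen-19,6-olide | Oc1c(C(C)C)c(O)c(O)c2c1C=C3OC(=O)[C@@]4(C)CC[C@@H](O)C(=C2)[C@@H]34
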